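**Plan**

1. Labels: O1–C5–C6=C7–C8 is the dihydrofuran ring. C5 (bearing CH3) and C6 are shared with the cyclohexane C1–C6, C3 carries OH, C9 is the butenolide α-carbon, and the acetylenic end is primed. Cuts: the C=C next to the fifteen-carbon acetylenic unit (olefination); the butenolide O–C bond and the bond from its ylidene carbon to the ring CH (coupling/lactonization); C8–C9 (allenolate addition); and, in the dihydrofuran ring, C6=C7 together with the O1–C8 link (domino acylation/Wittig).
2. Forward: (4R,6R)-actinol feeds both ends. Right end: silyl ether, α-ketol, then the dihydrofuran ring is closed at the lactone level by one-pot O-acylation/intramolecular Wittig reaction with Ph3P=C=C=O. Then reductive acetylation, the C8–C9 bond, the butenolide ring by Pd/Cu coupling–lactonization with a dienynal, Horner–Wadsworth–Emmons union with the acetylenic phosphonate, and desilylation.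
3. Enabling feature: in the dihydrofuran ring the oxygen-bearing quaternary C5 is bonded to the sp2 ring-fusion carbon C6, so C6=C7 is an olefinated α-ketol (O1–C5–C6=O). C6 lies between the quaternary carbons C1 and C5, so the ketone cannot enolize and is best reached by a tethered ylide; the ring fixes C8 cis to O1.
4. Helpers: C8 passes through the ring closure as a lactone carbonyl (one oxidation level too high) and is reduced afterwards. Silyl ethers mask both carbinols and a 4-methoxybenzyl ether masks the enynol; all are removed.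
5. Stereochemistry: C3 and C3′ come from actinol. C5 comes from enolate hydroxylation anti to the silyloxy group. C8 comes from a catalyst-controlled addition to the planar furanium ion. Double bonds come from the E-enynol, the Z-selective allenolate addition, anti-oxymetalation in the lactonization and E-selective olefinations.

Key step: step 3

Assumption: (4R,6R)-actinol (1), the industrial zeaxanthin building block, is taken as a commercial chiral starting material.

**Route**

Step 1
Reactants: 1 (4R,6R)-4-hydroxy-2,2,6-trimethylcyclohexanone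
Product: 2 (4R,6R)-4-(tert-butyldimethylsilyloxy)-2,2,6-trimethylcyclohexanone
Conditions: TBSCl, imidazole, DMF, 20 °C
Reagents that add atoms: tert-butyldimethylsilyl chloride, CC(C)(C)[Si](C)(C)Cl
Why: Imidazole-mediated silyl ether formation at the only hydroxyl should proceed cleanly and leaves the ketone and both stereocentres untouched.

Step 2
Reactants: 2 (4R,6R)-4-(tert-butyldimethylsilyloxy)-2,2,6-trimethylcyclohexanone
Product: 3 (2R,4S)-4-(tert-butyldimethylsilyloxy)-2-hydroxy-2,6,6-trimethylcyclohexanone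
Conditions: KN(SiMe3)2, THF, −78 °C; then 2-(phenylsulfonyl)-3-phenyloxaziridine, −78 °C
Reagents that add atoms: 2-(phenylsulfonyl)-3-phenyloxaziridine, O=S(=O)(N1OC1c1ccccc1)c1ccccc1
Why: The enolate can form only on the CH(CH3) side (the other α-carbon is quaternary), and its electrophilic hydroxylation by the N-sulfonyloxaziridine (enolate oxidation) should occur on the face anti to the silyloxy group, which sets the tertiary carbinol centre (the later C5) with OH trans to OSi and erases the former methine centre.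

Step 3
Reactants: 3 (2R,4S)-4-(tert-butyldimethylsilyloxy)-2-hydroxy-2,6,6-trimethylcyclohexanone; 4 ketenylidenetriphenylphosphorane
Product: 6 (6S,7aR)-6-(tert-butyldimethylsilyloxy)-4,4,7a-trimethyl-5,6,7,7a-tetrahydro-1-benzofuran-2(4H)-one, via ylide ester 5 (not isolated)
Conditions: toluene, 110 °C
Reagents that add atoms: none
Why: The tertiary hydroxyl adds across the C=C of the cumulated ylide 4 (O-acylation) to give the ester-stabilised ylide 5, whose carbanion carbon (C7) attacks the neighbouring C6 ketone, and the oxaphosphetane collapses with loss of Ph3P=O to the C6=C7 double bond. The closest known reaction type is the domino addition/intramolecular Wittig synthesis of butenolides from α-hydroxy ketones and ketenylidenetriphenylphosphorane, a formal (3+2) annulation of an O–C–C=O unit with a two-carbon unit. The ring O1–C5–C6–C7–C8 closes by 5-exo-trig addition of the ylide carbon to the carbonyl followed by syn-cycloreversion. No stereocentre is created: C5 is retained, and the ring forces C8 cis to O1 on the new trisubstituted alkene, a geometry that an intermolecular olefination of this hindered ketone could not guarantee. The step needs chemoselectivity for acylation and olefination over enolisation, α-ketol shift or intermolecular Wittig reaction; this is secured because the ketone is non-enolisable (C1 and C5 quaternary), the medium is neutral and the ylide is held next to the carbonyl.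

Step 4
Reactants: 6 (6S,7aR)-6-(tert-butyldimethylsilyloxy)-4,4,7a-trimethyl-5,6,7,7a-tetrahydro-1-benzofuran-2(4H)-one
Product: 8 (6S,7aR)-6-(tert-butyldimethylsilyloxy)-4,4,7a-trimethyl-2,4,5,6,7,7a-hexahydro-1-benzofuran-2-yl acetate (both C2 epimers), via aluminium hemiacetal 7 (not isolated)
Conditions: iBu2AlH, CH2Cl2, −78 °C; then pyridine, DMAP, Ac2O, −78 → 0 °C
Reagents that add atoms: acetic anhydride, CC(=O)OC(C)=O
Why: Hydride adds 1,2 to the lactone carbonyl and the tetrahedral aluminium hemiacetal, stable at −78 °C, is acylated in the same flask (reductive acetylation of a lactone), so that C8 is brought down to the acetal level as an ionisable allylic acetate whose two epimers lead to the same cation.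

Step 5
Reactants: 8 (6S,7aR)-6-(tert-butyldimethylsilyloxy)-4,4,7a-trimethyl-2,4,5,6,7,7a-hexahydro-1-benzofuran-2-yl acetate; 9 trimethylsilyl prop-2-ynoate
Product: 11 (2Z)-2-[(2R,6S,7aR)-6-(tert-butyldimethylsilyloxy)-4,4,7a-trimethyl-2,4,5,6,7,7a-hexahydro-1-benzofuran-2-yl]-3-iodoprop-2-enoic acid, via trimethylsilyl ester 10 (not isolated)
Conditions: 9, Me3SiI, CH2Cl2, −78 °C; then 8, chiral imidodiphosphorimidate acid (3 mol %), −78 → −40 °C; aqueous NaH2PO4
Reagents that add atoms: iodotrimethylsilane, C[Si](C)(C)I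
Why: Proposed new method: Me3SiI should add in conjugate fashion to the silyl ynoate 9 to give a bis-silyl iodoallenolate (a cumulated silyl ketene acetal); the silylated chiral acid ionises acetate 8 to the 2H-furanium ion (C8=O1+, allyl-stabilised through C7=C6, unable to lose a proton because C5 is quaternary), which stays paired with the confined chiral anion; the allenolate α-carbon then attacks C8 anti to iodine (hence Z) on the face left open by the anion, so that C8 (2R) is set by the catalyst, the cation itself being almost unbiased because C5 carries CH3 on one face and CH2 on the other; aqueous work-up cleaves silyl ester 10; the closest known reaction types are the halo-aldol (β-iodo Morita–Baylis–Hillman) three-component coupling of aldehydes, propiolates and Me3SiI and the imidodiphosphorimidate-catalysed addition of silyl ketene acetals to cyclic oxocarbenium ions made from lactol acetates.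

Step 6
Reactants: 12 (2E)-3-methylpent-2-en-4-yn-1-ol
Product: 13 (2E)-3-methylpent-2-en-4-ynal
Conditions: MnO2, CH2Cl2, 20 °C
Reagents that add atoms: none
Why: MnO2 oxidises the allylic alcohol chemoselectively to the enal (allylic oxidation) without touching the terminal alkyne or the E geometry.

Step 7
Reactants: 13 (2E)-3-methylpent-2-en-4-ynal; 14 (triphenylphosphoranylidene)acetaldehyde
Product: 15 (2E,4E)-5-methylhepta-2,4-dien-6-ynal
Conditions: toluene, 70 °C
Reagents that add atoms: none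
Why: Wittig olefination with the stabilised formylmethylene ylide extends the enal by two carbons with E selectivity, and the less electrophilic dienal product should resist a second homologation.

Step 8
Reactants: 11 (2Z)-2-[(2R,6S,7aR)-6-(tert-butyldimethylsilyloxy)-4,4,7a-trimethyl-2,4,5,6,7,7a-hexahydro-1-benzofuran-2-yl]-3-iodoprop-2-enoic acid; 15 (2E,4E)-5-methylhepta-2,4-dien-6-ynal
Product: 17 (2E,4E,6Z)-6-{4-[(2R,6S,7aR)-6-(tert-butyldimethylsilyloxy)-4,4,7a-trimethyl-2,4,5,6,7,7a-hexahydro-1-benzofuran-2-yl]-5-oxofuran-2(5H)-ylidene}-5-methylhexa-2,4-dienal, via enynoic acid 16 (not isolated)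
Conditions: Pd(PPh3)4 (5 mol %), CuI (10 mol %), Et3N, MeCN, 20 °C
Reagents that add atoms: none
Why: Sonogashira coupling of the vinyl iodide with the terminal alkyne keeps the Z geometry, and the resulting (Z)-enynoic acid should cyclise in the same flask by metal-promoted 5-exo-dig anti-addition of the carboxylate to the alkyne, the well-known tandem route from (Z)-3-iodoacrylic acids to (Z)-ylidenebutenolides.

Step 9
Reactants: 12 (2E)-3-methylpent-2-en-4-yn-1-ol
Product: 18 1-methoxy-4-({[(2E)-3-methylpent-2-en-4-yn-1-yl]oxy}methyl)benzene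
Conditions: NaH, 4-methoxybenzyl chloride, Bu4NI (cat.), THF, 0 → 20 °C
Reagents that add atoms: 4-methoxybenzyl chloride, COc1ccc(CCl)cc1
Why: Williamson etherification of the alkoxide (the alkyne C–H is far less acidic than O–H) masks the allylic alcohol as an oxidatively removable ether.

Step 10
Reactants: 18 1-methoxy-4-({[(2E)-3-methylpent-2-en-4-yn-1-yl]oxy}methyl)benzene; 2 (4R,6R)-4-(tert-butyldimethylsilyloxy)-2,2,6-trimethylcyclohexanone
Product: 19 (4R,6R)-4-(tert-butyldimethylsilyloxy)-1-{(3E)-5-[(4-methoxybenzyl)oxy]-3-methylpent-3-en-1-yn-1-yl}-2,2,6-trimethylcyclohexan-1-ol (C1 epimers)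
Conditions: BuLi, THF, −78 °C; then 2, −78 → 0 °C
Reagents that add atoms: none
Why: The lithium acetylide adds 1,2 to the hindered ketone, as is usual for 2,2,6-trimethylcyclohexanones; the new carbinol centre and the adjacent methine need no control because both become sp2 in the next step.

Step 11
Reactants: 19 (4R,6R)-4-(tert-butyldimethylsilyloxy)-1-{(3E)-5-[(4-methoxybenzyl)oxy]-3-methylpent-3-en-1-yn-1-yl}-2,2,6-trimethylcyclohexan-1-ol
Product: 20 tert-butyl{[(1R)-4-{(3E)-5-[(4-methoxybenzyl)oxy]-3-methylpent-3-en-1-yn-1-yl}-3,5,5-trimethylcyclohex-3-en-1-yl]oxy}dimethylsilane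
Conditions: POCl3, pyridine, 90 °C
Reagents that add atoms: none
Why: Elimination through the dichlorophosphate can take only the methine hydrogen, since the other neighbour of the carbinol carbon is quaternary, and should give the conjugated tetrasubstituted enyne.

Step 12
Reactants: 20 tert-butyl{[(1R)-4-{(3E)-5-[(4-methoxybenzyl)oxy]-3-methylpent-3-en-1-yn-1-yl}-3,5,5-trimethylcyclohex-3-en-1-yl]oxy}dimethylsilane
Product: 21 (2E)-5-[(4R)-4-(tert-butyldimethylsilyloxy)-2,6,6-trimethylcyclohex-1-en-1-yl]-3-methylpent-2-en-4-yn-1-ol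
Conditions: DDQ, CH2Cl2/aqueous pH 7 buffer, 0 °C
Reagents that add atoms: none
Why: DDQ oxidises the electron-rich benzyl ether (oxidative ether cleavage) and releases the primary allylic alcohol while the silyl ether survives.

Step 13
Reactants: 21 (2E)-5-[(4R)-4-(tert-butyldimethylsilyloxy)-2,6,6-trimethylcyclohex-1-en-1-yl]-3-methylpent-2-en-4-yn-1-ol
Product: 22 {[(1R)-4-[(3E)-5-bromo-3-methylpent-3-en-1-yn-1-yl]-3,5,5-trimethylcyclohex-3-en-1-yl]oxy}(tert-butyl)dimethylsilane
Conditions: PBr3, pyridine (cat.), Et2O, −20 °C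
Reagents that add atoms: phosphorus tribromide, BrP(Br)Br
Why: Bromide displaces the phosphite ester of the primary allylic alcohol at low temperature, which should keep the E geometry and the silyl ether.

Step 14
Reactants: 22 {[(1R)-4-[(3E)-5-bromo-3-methylpent-3-en-1-yn-1-yl]-3,5,5-trimethylcyclohex-3-en-1-yl]oxy}(tert-butyl)dimethylsilane
Product: 23 diethyl {(2E)-5-[(4R)-4-(tert-butyldimethylsilyloxy)-2,6,6-trimethylcyclohex-1-en-1-yl]-3-methylpent-2-en-4-yn-1-yl}phosphonate
Conditions: P(OEt)3, 100 °C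
Reagents that add atoms: triethyl phosphite, CCOP(OCC)OCC
Why: The Michaelis–Arbuzov reaction of the primary allylic bromide with triethyl phosphite gives the allylic phosphonate.

Step 15
Reactants: 23 diethyl {(2E)-5-[(4R)-4-(tert-butyldimethylsilyloxy)-2,6,6-trimethylcyclohex-1-en-1-yl]-3-methylpent-2-en-4-yn-1-yl}phosphonate; 17 (2E,4E,6Z)-6-{4-[(2R,6S,7aR)-6-(tert-butyldimethylsilyloxy)-4,4,7a-trimethyl-2,4,5,6,7,7a-hexahydro-1-benzofuran-2-yl]-5-oxofuran-2(5H)-ylidene}-5-methylhexa-2,4-dienal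
Product: 24 bis(tert-butyldimethylsilyl) ether of the target
Conditions: KN(SiMe3)2, THF, −78 °C; then 17, −78 → −30 °C
Reagents that add atoms: none
Why: Horner–Wadsworth–Emmons olefination with the preformed allylic phosphonate carbanion should join the halves through a new E double bond, the aldehyde being far more electrophilic than the lactone at low temperature.

Step 16
Reactants: 24 bis(tert-butyldimethylsilyl) ether of the target
Product: 25 (5Z)-3-[(2R,6S,7aR)-6-hydroxy-4,4,7a-trimethyl-2,4,5,6,7,7a-hexahydro-1-benzofuran-2-yl]-5-{(2E,4E,6E,8E)-11-[(4R)-4-hydroxy-2,6,6-trimethylcyclohex-1-en-1-yl]-2,9-dimethylundeca-2,4,6,8-tetraen-10-yn-1-ylidene}furan-2(5H)-one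
Conditions: Et3N·3HF, THF/MeCN, 20 °C, dark
Reagents that add atoms: none
Why: Amine hydrofluoride cleaves both silyl ethers under nearly neutral conditions, which should avoid base-induced opening of the butenolide and acid-induced epimerisation at C8.

**Compound list**

1 | (4R,6R)-4-hydroxy-2,2,6-trimethylcyclohexanone (actinol) | O=C1C(C)(C)C[C@H](O)C[C@H]1C | starting material
2 | (4R,6R)-4-(tert-butyldimethylsilyloxy)-2,2,6-trimethylcyclohexanone | O=C1C(C)(C)C[C@H](O[Si](C)(C)C(C)(C)C)C[C@H]1C | intermediate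
3 | (2R,4S)-4-(tert-butyldimethylsilyloxy)-2-hydroxy-2,6,6-trimethylcyclohexanone | O=C1C(C)(C)C[C@H](O[Si](C)(C)C(C)(C)C)C[C@@]1(C)O | intermediate
4 | ketenylidenetriphenylphosphorane | O=C=C=P(c1ccccc1)(c1ccccc1)c1ccccc1 | starting material
5 | (1R,5S)-5-(tert-butyldimethylsilyloxy)-1,3,3-trimethyl-2-oxocyclohexyl (triphenylphosphoranylidene)acetate | O=C1C(C)(C)C[C@H](O[Si](C)(C)C(C)(C)C)C[C@@]1(C)OC(=O)C=P(c1ccccc1)(c1ccccc1)c1ccccc1 | intermediate
6 | (6S,7aR)-6-(tert-butyldimethylsilyloxy)-4,4,7a-trimethyl-5,6,7,7a-tetrahydro-1-benzofuran-2(4H)-one | O=C1C=C2C(C)(C)C[C@H](O[Si](C)(C)C(C)(C)C)C[C@@]2(C)O1 | intermediate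
7 | {[(6S,7aR)-6-(tert-butyldimethylsilyloxy)-4,4,7a-trimethyl-2,4,5,6,7,7a-hexahydro-1-benzofuran-2-yl]oxy}diisobutylalane | CC(C)C[Al](CC(C)C)OC1C=C2C(C)(C)C[C@H](O[Si](C)(C)C(C)(C)C)C[C@@]2(C)O1 | intermediate
8 | (6S,7aR)-6-(tert-butyldimethylsilyloxy)-4,4,7a-trimethyl-2,4,5,6,7,7a-hexahydro-1-benzofuran-2-yl acetate (both C2 epimers) | CC(=O)OC1C=C2C(C)(C)C[C@H](O[Si](C)(C)C(C)(C)C)C[C@@]2(C)O1 | intermediate
9 | trimethylsilyl prop-2-ynoate | C#CC(=O)O[Si](C)(C)C | starting material
10 | trimethylsilyl (2Z)-2-[(2R,6S,7aR)-6-(tert-butyldimethylsilyloxy)-4,4,7a-trimethyl-2,4,5,6,7,7a-hexahydro-1-benzofuran-2-yl]-3-iodoprop-2-enoate | C[Si](C)(C)OC(=O)/C(=C\I)[C@H]1C=C2C(C)(C)C[C@H](O[Si](C)(C)C(C)(C)C)C[C@@]2(C)O1 | intermediate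
11 | (2Z)-2-[(2R,6S,7aR)-6-(tert-butyldimethylsilyloxy)-4,4,7a-trimethyl-2,4,5,6,7,7a-hexahydro-1-benzofuran-2-yl]-3-iodoprop-2-enoic acid | OC(=O)/C(=C\I)[C@H]1C=C2C(C)(C)C[C@H](O[Si](C)(C)C(C)(C)C)C[C@@]2(C)O1 | intermediate
12 | (2E)-3-methylpent-2-en-4-yn-1-ol | C#C/C(C)=C/CO | starting material
13 | (2E)-3-methylpent-2-en-4-ynal | C#C/C(C)=C/C=O | intermediate
14 | (triphenylphosphoranylidene)acetaldehyde | O=CC=P(c1ccccc1)(c1ccccc1)c1ccccc1 | starting material
15 | (2E,4E)-5-methylhepta-2,4-dien-6-ynal | C#C/C(C)=C/C=C/C=O | intermediate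
16 | (2Z,6E,8E)-2-[(2R,6S,7aR)-6-(tert-butyldimethylsilyloxy)-4,4,7a-trimethyl-2,4,5,6,7,7a-hexahydro-1-benzofuran-2-yl]-6-methyl-10-oxodeca-2,6,8-trien-4-ynoic acid | OC(=O)/C(=C\C#C/C(C)=C/C=C/C=O)[C@H]1C=C2C(C)(C)C[C@H](O[Si](C)(C)C(C)(C)C)C[C@@]2(C)O1 | intermediate
17 | (2E,4E,6Z)-6-{4-[(2R,6S,7aR)-6-(tert-butyldimethylsilyloxy)-4,4,7a-trimethyl-2,4,5,6,7,7a-hexahydro-1-benzofuran-2-yl]-5-oxofuran-2(5H)-ylidene}-5-methylhexa-2,4-dienal | O=C/C=C/C=C(C)/C=C1/C=C([C@H]2C=C3C(C)(C)C[C@H](O[Si](C)(C)C(C)(C)C)C[C@@]3(C)O2)C(=O)O1 | intermediate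
18 | 1-methoxy-4-({[(2E)-3-methylpent-2-en-4-yn-1-yl]oxy}methyl)benzene | C#C/C(C)=C/COCc1ccc(OC)cc1 | intermediate
19 | (4R,6R)-4-(tert-butyldimethylsilyloxy)-1-{(3E)-5-[(4-methoxybenzyl)oxy]-3-methylpent-3-en-1-yn-1-yl}-2,2,6-trimethylcyclohexan-1-ol (C1 epimers) | OC1(C#C/C(C)=C/COCc2ccc(OC)cc2)C(C)(C)C[C@H](O[Si](C)(C)C(C)(C)C)C[C@H]1C | intermediate
20 | tert-butyl{[(1R)-4-{(3E)-5-[(4-methoxybenzyl)oxy]-3-methylpent-3-en-1-yn-1-yl}-3,5,5-trimethylcyclohex-3-en-1-yl]oxy}dimethylsilane | CC1=C(C#C/C(C)=C/COCc2ccc(OC)cc2)C(C)(C)C[C@H](O[Si](C)(C)C(C)(C)C)C1 | intermediate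
21 | (2E)-5-[(4R)-4-(tert-butyldimethylsilyloxy)-2,6,6-trimethylcyclohex-1-en-1-yl]-3-methylpent-2-en-4-yn-1-ol | CC1=C(C#C/C(C)=C/CO)C(C)(C)C[C@H](O[Si](C)(C)C(C)(C)C)C1 | intermediate
22 | {[(1R)-4-[(3E)-5-bromo-3-methylpent-3-en-1-yn-1-yl]-3,5,5-trimethylcyclohex-3-en-1-yl]oxy}(tert-butyl)dimethylsilane | CC1=C(C#C/C(C)=C/CBr)C(C)(C)C[C@H](O[Si](C)(C)C(C)(C)C)C1 | intermediate
23 | diethyl {(2E)-5-[(4R)-4-(tert-butyldimethylsilyloxy)-2,6,6-trimethylcyclohex-1-en-1-yl]-3-methylpent-2-en-4-yn-1-yl}phosphonate | CC1=C(C#C/C(C)=C/CP(=O)(OCC)OCC)C(C)(C)C[C@H](O[Si](C)(C)C(C)(C)C)C1 | intermediate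
24 | bis(tert-butyldimethylsilyl) ether of the target | CC1=C(C#C/C(C)=C/C=C/C=C/C=C(C)/C=C2/C=C([C@H]3C=C4C(C)(C)C[C@H](O[Si](C)(C)C(C)(C)C)C[C@@]4(C)O3)C(=O)O2)C(C)(C)C[C@H](O[Si](C)(C)C(C)(C)C)C1 | intermediate
25 | (5Z)-3-[(2R,6S,7aR)-6-hydroxy-4,4,7a-trimethyl-2,4,5,6,7,7a-hexahydro-1-benzofuran-2-yl]-5-{(2E,4E,6E,8E)-11-[(4R)-4-hydroxy-2,6,6-trimethylcyclohex-1-en-1-yl]-2,9-dimethylundeca-2,4,6,8-tetraen-10-yn-1-ylidene}furan-2(5H)-one | CC1=C(C#C/C(C)=C/C=C/C=C/C=C(C)/C=C2/C=C([C@H]3C=C4C(C)(C)C[C@H](O)C[C@@]4(C)O3)C(=O)O2)C(C)(C)C[C@H](O)C1 | target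

**Count and risks**

Total step count: 16. Longest linear sequence: 8 steps (1 → 2 → 3 → 6 → 8 → 11 → 17 → 24 → 25; the branch through 18 to 23 is equally long).

Steps most likely to fail:

1. Step 5 (Proposed new method). The chiral anion may discriminate the two faces of the nearly unbiased furanium ion poorly, so that both C8 epimers form; uncatalysed ionisation by residual Me3SiI would add to this. The fallback fixes C8 before the ring is closed and uses known reactions; it sets out from 3 and comes back at 11. Methylenation of 3 (Ph3P=CH2 from Ph3PCH3Br and KOtBu, toluene, 90 °C) should give (1R,5S)-5-(tert-butyldimethylsilyloxy)-1,3,3-trimethyl-2-methylidenecyclohexan-1-ol F1. Separately, the catalytic enantioselective halo-aldol three-component coupling of acrolein, methyl propiolate and Me3SiI (chiral oxazaborolidinium salt, −78 °C) should give methyl (2Z)-2-[(1R)-1-hydroxyprop-2-en-1-yl]-3-iodoprop-2-enoate F2, which ClCO2Me and pyridine convert into the carbonate methyl (2Z)-3-iodo-2-[(1R)-1-(methoxycarbonyloxy)prop-2-en-1-yl]prop-2-enoate F3. The alkoxide of F1 with monovalent copper (LiN(SiMe3)2, then CuI) should replace the carbonate of F3 with net retention under RhCl(PPh3)3/P(OMe)3 (enantiospecific rhodium-catalysed allylic etherification), giving the diene ether methyl (2Z)-2-[(1R)-1-{[(1R,5S)-5-(tert-butyldimethylsilyloxy)-1,3,3-trimethyl-2-methylidenecyclohexyl]oxy}prop-2-en-1-yl]-3-iodoprop-2-enoate F4. Ring-closing metathesis (second-generation Hoveyda–Grubbs catalyst, RuCl2(=CH-C6H4-2-OiPr)(H2IMes), toluene, 80 °C) would then close the same C6=C7 bond and give methyl (2Z)-2-[(2R,6S,7aR)-6-(tert-butyldimethylsilyloxy)-4,4,7a-trimethyl-2,4,5,6,7,7a-hexahydro-1-benzofuran-2-yl]-3-iodoprop-2-enoate F5; saponification (LiOH, THF/water, 0 °C) returns to 11.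

2. Step 15. The strongly basic phosphonate carbanion may attack the ylidene butenolide (acyl substitution or conjugate addition) or abstract the C8 hydrogen, and double-bond geometry may erode. The fallback reverses the order of the last two carbon–carbon bond formations so that no strong base meets the butenolide; it sets out from 23 and comes back at 24. The same olefination applied to 23 and dienynal 15 (KN(SiMe3)2, THF, −78 °C) should give tert-butyl({(1R)-4-[(3E,5E,7E,9E)-3,10-dimethyldodeca-3,5,7,9-tetraene-1,11-diyn-1-yl]-3,5,5-trimethylcyclohex-3-en-1-yl}oxy)dimethylsilane F6. The coupling–lactonization of step 8, now between 11 and F6 (Pd(PPh3)4, CuI, Et3N, MeCN), should pass through (2Z,6E,8E,10E,12E)-2-[(2R,6S,7aR)-6-(tert-butyldimethylsilyloxy)-4,4,7a-trimethyl-2,4,5,6,7,7a-hexahydro-1-benzofuran-2-yl]-15-[(4R)-4-(tert-butyldimethylsilyloxy)-2,6,6-trimethylcyclohex-1-en-1-yl]-6,13-dimethylpentadeca-2,6,8,10,12-pentaene-4,14-diynoic acid F7 and give 24.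

3. Step 3. Addition of the hindered tertiary hydroxyl to the cumulated ylide may be slow at a temperature at which the α-ketol begins to rearrange. The fallback closes the ring stepwise by an anionic olefination; it sets out from 3 and comes back at 6. Esterification with diethylphosphonoacetic acid (DCC, DMAP, CH2Cl2) should give (1R,5S)-5-(tert-butyldimethylsilyloxy)-1,3,3-trimethyl-2-oxocyclohexyl (diethoxyphosphoryl)acetate F8, and intramolecular Horner–Wadsworth–Emmons reaction (NaH, THF, 0 → 20 °C) then forms the same C6=C7 bond and gives 6.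

**Further compounds**

F1 | step 5 | (1R,5S)-5-(tert-butyldimethylsilyloxy)-1,3,3-trimethyl-2-methylidenecyclohexan-1-ol | C=C1C(C)(C)C[C@H](O[Si](C)(C)C(C)(C)C)C[C@@]1(C)O
F2 | step 5 | methyl (2Z)-2-[(1R)-1-hydroxyprop-2-en-1-yl]-3-iodoprop-2-enoate | COC(=O)/C(=C\I)[C@H](O)C=C
F3 | step 5 | methyl (2Z)-3-iodo-2-[(1R)-1-(methoxycarbonyloxy)prop-2-en-1-yl]prop-2-enoate | COC(=O)/C(=C\I)[C@H](OC(=O)OC)C=C
F4 | step 5 | methyl (2Z)-2-[(1R)-1-{[(1R,5S)-5-(tert-butyldimethylsilyloxy)-1,3,3-trimethyl-2-methylidenecyclohexyl]oxy}prop-2-en-1-yl]-3-iodoprop-2-enoate | C=C1C(C)(C)C[C@H](O[Si](C)(C)C(C)(C)C)C[C@@]1(C)O[C@H](C=C)/C(=C/I)C(=O)OC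
F5 | step 5 | methyl (2Z)-2-[(2R,6S,7aR)-6-(tert-butyldimethylsilyloxy)-4,4,7a-trimethyl-2,4,5,6,7,7a-hexahydro-1-benzofuran-2-yl]-3-iodoprop-2-enoate | COC(=O)/C(=C\I)[C@H]1C=C2C(C)(C)C[C@H](O[Si](C)(C)C(C)(C)C)C[C@@]2(C)O1
F6 | step 15 | tert-butyl({(1R)-4-[(3E,5E,7E,9E)-3,10-dimethyldodeca-3,5,7,9-tetraene-1,11-diyn-1-yl]-3,5,5-trimethylcyclohex-3-en-1-yl}oxy)dimethylsilane | CC1=C(C#C/C(C)=C/C=C/C=C/C=C(C)/C#C)C(C)(C)C[C@H](O[Si](C)(C)C(C)(C)C)C1
F7 | step 15 | (2Z,6E,8E,10E,12E)-2-[(2R,6S,7aR)-6-(tert-butyldimethylsilyloxy)-4,4,7a-trimethyl-2,4,5,6,7,7a-hexahydro-1-benzofuran-2-yl]-15-[(4R)-4-(tert-butyldimethylsilyloxy)-2,6,6-trimethylcyclohex-1-en-1-yl]-6,13-dimethylpentadeca-2,6,8,10,12-pentaene-4,14-diynoic acid | CC1=C(C#C/C(C)=C/C=C/C=C/C=C(C)/C#C/C=C(\C(O)=O)[C@H]2C=C3C(C)(C)C[C@H](O[Si](C)(C)C(C)(C)C)C[C@@]3(C)O2)C(C)(C)C[C@H](O[Si](C)(C)C(C)(C)C)C1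
F8 | step 3 | (1R,5S)-5-(tert-butyldimethylsilyloxy)-1,3,3-trimethyl-2-oxocyclohexyl (diethoxyphosphoryl)acetate | O=C1C(C)(C)C[C@H](O[Si](C)(C)C(C)(C)C)C[C@@]1(C)OC(=O)CP(=O)(OCC)OCC
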